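Everything rests on breaking the crowded C5–C6 bond of ring A (C1–C6), the bond between the gem-dimethyl carbon and the spiro carbon. Ring B (C6–C11) is read as a para-substituted phenol with its oxygen at C9, so the precursor is the flat, racemic 4-(1-hydroxy-2,2-dimethylcyclopentyl)phenol. Two-electron oxidation makes the para carbon C6 electrophilic, and tertiary C5 migrates to it from the carbinol carbon C1. One operation thus enlarges the cyclopentanol to the cyclohexanone, joins the two quaternary carbons, creates the spiro centre and leaves a prochiral dienone. Catalytic desymmetrisation sets C6; C6 relays to C1, and a silicon tether relays C1 to C3.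

Key step: step 2

Locants: all spiro compounds carry the numbering of the target. C1 is the carbinol carbon, C3 is CHBr, C5 is CMe2, C6 is the spiro carbon, C7=C8 is the ring olefin, and C9 carries =CHBr. The target is (1S,3R,6S,9E)-3-bromo-9-(bromomethylidene)-1,5,5-trimethylspiro[5.5]undec-7-en-1-ol.

Assumption: the sense of induction of the copper hydride catalyst on dienone 7 cannot be derived from first principles. (R,R)-Ph-BPE is written, and the (S,S) ligand is used instead if it delivers the (6R) enone.

Step 1
Reactants: 1 (4-bromophenoxy)(tert-butyl)dimethylsilane; 2 2,2-dimethylcyclopentan-1-one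
Product: 5 4-(1-hydroxy-2,2-dimethylcyclopentyl)phenol (racemic), via aryllithium 3 (not isolated), via silyl ether carbinol 4 (not isolated)
Conditions: 1, n-BuLi, THF, −78 °C; then 2, −78 → 0 °C; then TBAF, 0 °C → rt; aq. NH4Cl
Reagents that add atoms: none
Why: Bromine–lithium exchange, 1,2-addition of the aryllithium to the ketone and fluoride desilylation in the same flask should give the free phenol, and the carbinol centre is deliberately formed racemic because step 2 erases it.

Step 2
Reactants: 5 4-(1-hydroxy-2,2-dimethylcyclopentyl)phenol
Product: 7 5,5-dimethylspiro[5.5]undeca-7,10-diene-1,9-dione, via aryloxyiodane 6 (not isolated)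
Conditions: PhI(OAc)2 (1.1 equiv), (CF3)2CHOH, 0 °C, short reaction time
Reagents that add atoms: none
Why: Ligand exchange of the phenol on iodine(III) gives aryloxyiodane 6, whose heterolysis in the ionising, non-nucleophilic solvent leaves a phenoxenium ion with positive charge at the para carbon C6 (umpolung of a normally nucleophilic position), and the adjacent carbinol answers with a semipinacol [1,2]-shift in which the C1–C5 bond moves to C6 while C1–OH becomes C1=O. The closest known reaction type is the hypervalent-iodine-mediated oxidative dearomatisation of 4-(1-hydroxyalkyl)phenols with 1,2-alkyl shift (oxidative Wagner–Meerwein/semipinacol transposition), of which the enlargement of a 1-arylcycloalkanol is the cyclic version. No ring is closed in the Baldwin sense, because the six-membered ring arises by suprafacial insertion of C6 into the C1–C5 bond of the five-membered ring through a three-centre transition state. No stereocentre is created, since C6 carries two enantiotopic enone arms and the carbinol centre of 5 is erased, so racemic 5 suffices. The step needs migration of C5 and not of C2, which the substrate secures because the tertiary carbon carries the developing positive charge far better than the CH2 group and its departure relieves the aryl/gem-dimethyl compression. It also needs the shift to outrun solvent capture at C6 and ionisation of the benzylic alcohol, which the low nucleophilicity of the fluorinated alcohol, the low temperature and the short contact time secure.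

Step 3
Reactants: 7 5,5-dimethylspiro[5.5]undeca-7,10-diene-1,9-dione
Product: 9 (6S)-5,5-dimethylspiro[5.5]undec-7-ene-1,9-dione, via silyl dienol ether 8 (not isolated)
Conditions: Cu(OAc)2 (5 mol %), (R,R)-Ph-BPE (6 mol %), (EtO)2MeSiH (1.2 equiv), toluene, −20 °C; then 1 M HCl, THF, 0 °C
Reagents that add atoms: none
Why: In this copper hydride catalysed asymmetric conjugate reduction, a desymmetrisation of a prochiral 4,4-disubstituted cyclohexa-2,5-dienone, the chiral ligand tells the two enantiotopic enone arms apart through the acyl (C1) versus tert-alkyl (C5) substituents at C6 and so sets C6 as (S), while the silyl dienol ether 8 shields the second arm from over-reduction.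

Step 4
Reactants: 9 (6S)-5,5-dimethylspiro[5.5]undec-7-ene-1,9-dione
Product: 10 (6S,9E)-9-(bromomethylidene)-5,5-dimethylspiro[5.5]undec-7-en-1-one
Conditions: [Ph3PCH2Br]Br, NaHMDS, THF, −78 °C; then 9, −78 → −20 °C
Reagents that add atoms: (bromomethyl)triphenylphosphonium bromide, BrC[P+](c1ccccc1)(c1ccccc1)c1ccccc1.[Br-]
Why: In this Wittig bromomethylenation the open enone carbonyl C9 should react while the C1 ketone next to quaternary C6 stays inert, and kinetic oxaphosphetane formation is expected to place bromine syn to the bulkier sp3 flank C10 (the E isomer), any Z isomer being removed by chromatography.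

Step 5
Reactants: 10 (6S,9E)-9-(bromomethylidene)-5,5-dimethylspiro[5.5]undec-7-en-1-one
Product: 12 (6S,9E)-9-(bromomethylidene)-5,5-dimethylspiro[5.5]undeca-2,7-dien-1-one, via lithium enolate 11 (not isolated)
Conditions: LDA, THF, −78 °C; then PhS(Cl)=N-t-Bu, −78 °C
Reagents that add atoms: none
Why: In this Mukaiyama one-pot dehydrogenation C2 is the only enolisable position, the enolate is sulfur-functionalised and loses the sulfenamide by syn elimination at low temperature, and no palladium is present that could insert into the vinyl C–Br bond.

Step 6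
Reactants: 12 (6S,9E)-9-(bromomethylidene)-5,5-dimethylspiro[5.5]undeca-2,7-dien-1-one
Product: 13 (1S,6S,9E)-9-(bromomethylidene)-1,5,5-trimethylspiro[5.5]undeca-2,7-dien-1-ol
Conditions: MeLi, CeCl3, THF, −78 °C; aq. NH4Cl
Reagents that add atoms: methyllithium, [Li]C
Why: In this organocerium 1,2-addition the axial trajectory is closed on either face by whichever C5 methyl is axial, so methyl must pass the axial C6 arm, and the half-chair with the flat sp2 C7–H arm axial is less hindered than the one with C11H2 axial, which should deliver methyl syn to C7 and set C1 as (S), the minor epimer being removed by chromatography.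

Step 7
Reactants: 13 (1S,6S,9E)-9-(bromomethylidene)-1,5,5-trimethylspiro[5.5]undeca-2,7-dien-1-ol
Product: 16 (1S,3S,6S,9E)-9-(bromomethylidene)-1,5,5-trimethylspiro[5.5]undec-7-ene-1,3-diol, via dimethylsilyl ether 14 (not isolated), via oxasilolane 15 (not isolated)
Conditions: HMe2SiCl, Et3N, DMAP (cat.), CH2Cl2, 0 °C, filter; Karstedt catalyst (1 mol %), toluene, 60 °C; then 30 % H2O2, KF, KHCO3, THF–MeOH, rt
Reagents that add atoms: hydrogen peroxide, OO
Why: In this tethered intramolecular hydrosilylation of an allylic alcohol followed by Tamao–Fleming oxidation, the five-membered oxasilolane can only form by 5-endo delivery of silicon to C3 on the face of the C1 oxygen (C7=C8 lies anti to the C1–O bond in the favoured conformer), and oxidation with retention should give the cis-1,3-diol, so C1 sets C3 as (S).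

Step 8
Reactants: 16 (1S,3S,6S,9E)-9-(bromomethylidene)-1,5,5-trimethylspiro[5.5]undec-7-ene-1,3-diol
Product: 17 (1S,3R,6S,9E)-3-bromo-9-(bromomethylidene)-1,5,5-trimethylspiro[5.5]undec-7-en-1-ol
Conditions: CBr4, PPh3, CH2Cl2, 0 °C
Reagents that add atoms: tetrabromomethane, BrC(Br)(Br)Br
Why: In this Appel bromination the secondary C3 alcohol is activated in preference to the hindered tertiary C1 alcohol, and bromide displaces the axial oxyphosphonium group by SN2 with inversion, turning the (3S) alcohol into the equatorial (3R) bromide trans to the C1 hydroxyl.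

Compound list
1 | (4-bromophenoxy)(tert-butyl)dimethylsilane | CC(C)(C)[Si](C)(C)Oc1ccc(Br)cc1 | starting material
2 | 2,2-dimethylcyclopentan-1-one | CC1(C)CCCC1=O | starting material
3 | [4-(tert-butyldimethylsilyloxy)phenyl]lithium | [Li]c1ccc(O[Si](C)(C)C(C)(C)C)cc1 | intermediate
4 | 1-[4-(tert-butyldimethylsilyloxy)phenyl]-2,2-dimethylcyclopentan-1-ol (racemic, present as its lithium alkoxide) | CC1(C)CCCC1(O)c1ccc(O[Si](C)(C)C(C)(C)C)cc1 | intermediate
5 | 4-(1-hydroxy-2,2-dimethylcyclopentyl)phenol (racemic) | CC1(C)CCCC1(O)c1ccc(O)cc1 | intermediate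
6 | acetoxy(phenyl)-λ3-iodanyl ether of phenol 5 | CC(=O)OI(Oc1ccc(cc1)C1(O)CCCC1(C)C)c1ccccc1 | intermediate
7 | 5,5-dimethylspiro[5.5]undeca-7,10-diene-1,9-dione (achiral) | CC1(C)CCCC(=O)C12C=CC(=O)C=C2 | intermediate
8 | (6S)-9-[diethoxy(methyl)silyl]oxy-5,5-dimethylspiro[5.5]undeca-7,9-dien-1-one | CC1(C)CCCC(=O)[C@@]12C=CC(O[Si](C)(OCC)OCC)=CC2 | intermediate
9 | (6S)-5,5-dimethylspiro[5.5]undec-7-ene-1,9-dione | CC1(C)CCCC(=O)[C@@]12C=CC(=O)CC2 | intermediate
10 | (6S,9E)-9-(bromomethylidene)-5,5-dimethylspiro[5.5]undec-7-en-1-one | CC1(C)CCCC(=O)[C@@]12C=C/C(=C/Br)CC2 | intermediate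
11 | lithium C1,C2-enolate of 10 | CC1(C)CCC=C([O-])[C@@]12C=C/C(=C/Br)CC2.[Li+] | intermediate
12 | (6S,9E)-9-(bromomethylidene)-5,5-dimethylspiro[5.5]undeca-2,7-dien-1-one | CC1(C)CC=CC(=O)[C@@]12C=C/C(=C/Br)CC2 | intermediate
13 | (1S,6S,9E)-9-(bromomethylidene)-1,5,5-trimethylspiro[5.5]undeca-2,7-dien-1-ol (methyl syn to C7) | CC1(C)CC=C[C@](C)(O)[C@@]12C=C/C(=C/Br)CC2 | intermediate
14 | dimethylsilyl (Si–H) ether of 13 | CC1(C)CC=C[C@](C)(O[SiH](C)C)[C@@]12C=C/C(=C/Br)CC2 | intermediate
15 | 2,2-dimethyl-1,2-oxasilolane bridging O–C1 and C3 (silicon on C3 on the face of the C1 oxygen) | CC1(C)C[C@H]2C[C@](C)(O[Si]2(C)C)[C@@]13C=C/C(=C/Br)CC3 | intermediate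
16 | (1S,3S,6S,9E)-9-(bromomethylidene)-1,5,5-trimethylspiro[5.5]undec-7-ene-1,3-diol (cis-1,3-diol) | CC1(C)C[C@H](O)C[C@](C)(O)[C@@]12C=C/C(=C/Br)CC2 | intermediate
17 | (1S,3R,6S,9E)-3-bromo-9-(bromomethylidene)-1,5,5-trimethylspiro[5.5]undec-7-en-1-ol | CC1(C)C[C@@H](Br)C[C@](C)(O)[C@@]12C=C/C(=C/Br)CC2 | target

Total step count: 8. Longest linear sequence: 8 steps (from 1 or 2 to 17).

Steps most likely to fail

1. Step 6.
- What may go wrong: poor facial discrimination in the methyl transfer, because the two arms at C6 differ only as sp2 CH versus CH2, together with competing deprotonation at C4.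
- Fallback (sets out from 12, comes back at 17): the order of events in ring A is reversed so that C3 controls C1. Conjugate addition of HBr (one equivalent, CH2Cl2, −20 °C) to the ring A enone of 12 should give (3R,6S,9E)-3-bromo-9-(bromomethylidene)-5,5-dimethylspiro[5.5]undec-7-en-1-one F1. The addition is reversible, so the C3 epimer can be separated and returned to the equilibrium. The equatorial bromine of F1 fixes the chair with C7 axial. MeLi/CeCl3 at −78 °C, with a cold acidic quench that forestalls loss of HBr and Grob fragmentation of the alkoxide, should then add along the only open, equatorial trajectory and give 17 directly. This also bypasses steps 7 and 8.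

2. Step 7.
- What may go wrong: sluggish 5-endo closure on the hindered ring olefin, and diversion of the platinum hydride to the bromodiene (hydrosilylation or E/Z isomerisation).
- Fallback (sets out from 13, comes back at 16): the C3 oxygen is brought in intermolecularly and its configuration is set afterwards by hydride.
  - 9-BBN-H (two equivalents, the first consumed by the hydroxyl group) should hydroborate the isolated C2=C3 bond faster than the conjugated bromodiene. Boron goes to C3, away from quaternary C1 and anti to the borinate, giving the C3-(9-borabicyclo[3.3.1]nonan-9-yl) O-borinate F2.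
  - NaBO3 in the same flask should give (1S,3R,6S,9E)-9-(bromomethylidene)-1,5,5-trimethylspiro[5.5]undec-7-ene-1,3-diol F3. Any 16 formed alongside converges in the next operation.
  - Dess–Martin oxidation of the secondary alcohol should give (1S,6S,9E)-9-(bromomethylidene)-1-hydroxy-1,5,5-trimethylspiro[5.5]undec-7-en-3-one F4.
  - L-Selectride at −78 °C must attack F4 equatorially, because the axial C1 hydroxyl and the axial C5 methyl close the other face. This gives the axial alcohol 16.

3. Step 8.
- What may go wrong: E2 loss of the axial oxyphosphonium group toward C2 or C4 instead of substitution, and ionisation of the tertiary alcohol.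
- Fallback (sets out from 16, comes back at 17): both oxygens are tied into one leaving group.
  - 1,1′-Sulfonyldiimidazole and NaH in THF should give the six-membered cyclic sulfate F5. No ruthenium oxidant is used, so the diene is spared.
  - LiBr in THF should open F5 at the secondary carbon C3 with inversion, giving lithium (1S,3R,6S,9E)-3-bromo-9-(bromomethylidene)-1,5,5-trimethylspiro[5.5]undec-7-en-1-yl sulfate F6.
  - Catalytic H2SO4 with a little water in THF should cleave the S–O bond of F6 with retention at C1 and release 17.

Further compounds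
F1 | step 6 | (3R,6S,9E)-3-bromo-9-(bromomethylidene)-5,5-dimethylspiro[5.5]undec-7-en-1-one | CC1(C)C[C@@H](Br)CC(=O)[C@@]12C=C/C(=C/Br)CC2
F2 | step 7 | C3-(9-borabicyclo[3.3.1]nonan-9-yl) O-borinate derived from 13 | CC1(C)C[C@@H](B2C3CCCC2CCC3)C[C@](C)(OB2C3CCCC2CCC3)[C@@]14C=C/C(=C/Br)CC4
F3 | step 7 | (1S,3R,6S,9E)-9-(bromomethylidene)-1,5,5-trimethylspiro[5.5]undec-7-ene-1,3-diol | CC1(C)C[C@@H](O)C[C@](C)(O)[C@@]12C=C/C(=C/Br)CC2
F4 | step 7 | (1S,6S,9E)-9-(bromomethylidene)-1-hydroxy-1,5,5-trimethylspiro[5.5]undec-7-en-3-one | CC1(C)CC(=O)C[C@](C)(O)[C@@]12C=C/C(=C/Br)CC2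
F5 | step 8 | cyclic sulfate of diol 16 (O–C1 and O–C3 bridged by SO2) | CC1(C)C[C@H]2C[C@](C)(OS(=O)(=O)O2)[C@@]13C=C/C(=C/Br)CC3
F6 | step 8 | lithium (1S,3R,6S,9E)-3-bromo-9-(bromomethylidene)-1,5,5-trimethylspiro[5.5]undec-7-en-1-yl sulfate | CC1(C)C[C@@H](Br)C[C@](C)(OS(=O)(=O)[O-])[C@@]12C=C/C(=C/Br)CC2.[Li+]
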